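0.107 /d is the number we would start from: the spending constant of G, the fraction of the G present that is lost per day, as we read it from the maple run. You asked for a quick figure on west and north-east, and we reckon it with the fractions left, l for L and g for G, not with the fractions made.

| flask | L | G | remark | time |
|---|---|---|---|---|
| elm | 0.050 M | 0.80 mM | run made earlier |  |
| alder | 0.050 M | 1.2 mM | run made earlier |  |
| maple | 0.10 M | 1.6 mM | run made earlier |  |
| west | 0.050 M | 1.6 mM |  | 10 d |
| north-east | 0.050 M | 1.6 mM |  | 2.5 d |

| run | time / d | Z / % | L / % |
|---|---|---|---|
| elm | 0.833 | 11.1 | 89.2 |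
| elm | 2.50 | 31.4 | 69.8 |
| elm | 4.00 | 40.4 | 59.0 |
| elm | 6.00 | 53.2 | 44.5 |
| elm | 10.0 | 69.4 | 31.5 |
| elm | 12.0 | 73.8 | 25.7 |
| alder | 1.04 | 20.2 | 80.4 |
| alder | 1.67 | 26.7 | 75.0 |
| alder | 2.50 | 33.3 | 64.6 |
| alder | 4.00 | 49.6 | 50.3 |
| alder | 8.00 | 70.8 | 27.7 |
| alder | 12.0 | 82.5 | 19.2 |
| maple | 1.04 | 19.4 | 80.6 |
| maple | 1.67 | 27.5 | 70.3 |
| maple | 3.00 | 45.2 | 55.3 |
| maple | 6.00 | 66.6 | 32.0 |
| maple | 12.0 | 83.7 | 15.6 |

(readings scatter by 1 percentage point)

- the average divides the monomer in chains by the number of chains, living and dead together; two radicals that join make one chain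
- candidate steps: G -> 2 X; L + X -> Q + Z; L + Q -> Z + Q; 2 Q -> D; L -> E
- the earlier runs do not show the number of chains; that part of a forecast is a guess

* which of the two ends with the longer chains by the average number of monomer units in a chain (living and dead chains, two that joined counted as one) ("neither" if they lie within 10%) (west / north-east / neither)
* average number of monomer units in a chain (living and dead chains, two that joined counted as one) at the end, west
* average number of monomer units in a chain (living and dead chains, two that joined counted as one) at the end, north-east

At the last maple reading Z and L add up to 99.3%, so we count the L used as Z. We treat L as pseudo-first-order and take the mean slope −ln(l)/t. In maple it falls from 0.207 /d at 1.04 d to 0.155 /d at 12.0 d. The first slopes of maple and elm stand in a ratio of 1.51, near the 1.41 given by the root of their G charges. So we let the slope follow the root of G, which makes the mean slope up to t about a·exp(−s·t/4), with a start slope a of 0.213 /d. That gives s above. We assume a carries over to half the L of maple, at the same G charge.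

Two X per G, joining in pairs as Q, make one chain per G spent, so the length is (L charged)(1−l) over (G charged)(1−g). For west we reckon l = 19.5% and g = 34.4%, a length of 38.3. For north-east we reckon l = 60.7% and g = 76.6%, a length of 52.4. North-east is longer than west by a factor of 1.37, beyond the margin of 10%.

Your forecast names north-east, with 46 for west and 64 for north-east, on these grounds: “Two radicals per G that join in pairs give one chain per G consumed”. You assume an efficiency of 0.85 for that chain count where we take one; your ratio of north-east to west is 1.39, and ours is 1.37.

The flask gives north-east, with 40.5 for west and 56.0 for north-east.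

    G → 2 X (k = 1.16 × 10⁻⁶ /s)
    L + X → Q + Z (k = 13000 /M/s)
    L + Q → Z + Q, rate k3*[Q]*[L] (k = 70.6 /M/s)
    2 Q → D (k = 1.60 × 10⁶ /M/s)
    L → E (k = 1.13 × 10⁻⁸ /s)

With s as read, we put G left in north-east at 76.6%, where the flask holds 78% at 2.50 d. A neighbouring flask is north-east read at 6.0 d. For it the same reckoning gives l = 33.6% and g = 52.7%, so a length of 43.9. The simulated neighbour holds 32.2% of L and 55% of G, and its length is 46.7, shorter than the 56.0 of north-east.

The runs are calculated for an exercise, and the scatter is random.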